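## Analysis of the target

The target is an open-chain trifuran. Ring A is a 2,4-disubstituted furan carrying the (E)-2-methylprop-2-enoic acid at C2 and the chain at C4. Ring B, the central furan, is also 2,4-disubstituted. Ring C is a furan substituted only at C3. The chain from C4 of ring A runs CH2–CH2–CH2–CH(CH3)–CH2 to C2 of ring B, and a (CH2)3 tether joins C4 of ring B to C3 of ring C.

There is one stereocentre, the methyl-bearing carbon, which is (S) by the sequence rule. It relates to no other stereo-element, so it must be set absolutely. It is remote from all functionality and differs in its two arms only far from the centre, which makes it hard to address.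

All three furans are sensitive to strong acid, to electrophiles and to oxidants. The 2,4-pattern of rings A and B cannot be reached by direct substitution of furan, which favours the α-positions. The furylacrylic acid is a conjugated acceptor and is best made last.

The strategy rests on one feature: the stereocentre has a CH2 on each side. It can therefore be the terminus of a [3,3] shift in which the CH2 that later bonds to C2 of ring B comes from an acetamide unit. The other arm is then an (E)-alkene leading to ring A, and the alkene is saturated afterwards.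

## Retrosynthetic reasoning

**Acrylic acid.** Acid 30 is cut back to ester 29, and the trisubstituted C=C of 29 is cut between the CH attached to C2 of ring A and the methyl-bearing carbon, giving aldehyde 27 and the stabilised ylide 28. The conjugated acid is the most reactive part of the molecule, so it is installed last. The forward olefination only has to deliver the (E)-isomer, which a stabilised α-methyl ylide does by thermodynamic preference.

**Ring B.** Ring B of 27 is opened at the C3–C4 bond and at the O1–C2 bond. This leads to aldol 25 and from there to methyl ketone 16 and the α-silyloxy ketone 23. The cut is made here because C2 of ring B sits next to the CH2 that flanks the stereocentre. A carbonyl carbon at that position is exactly what a Claisen-type rearrangement leaves behind. The cut is also convergent, because ring C and its tether arrive in one piece with 23. The forward sequence is an aldol addition, then cyclisation of the freed primary alcohol onto the ketone and a double dehydration. The acid used for that also unmasks the aldehyde of ring A.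

**Methyl ketone.** Ketone 16 is cut at the CO–CH3 bond to amide 14 and methyllithium 15. Amide 14 comes from the unsaturated amide 13 by chemoselective saturation of the alkene. The reduction is placed directly after the rearrangement, while only one furan is present and before any enolate chemistry.

**Stereocentre (key disconnection).** In 13 the bond between the methyl-bearing carbon and the amide CH2 is cut, with transposition of the alkene. This gives the (R)-configured (E)-allylic alcohol 10 and the amide acetal 11. The C–C stereocentre is thus traded for a C–O stereocentre, which is far easier to set. The forward step must transfer the configuration completely, without acid that would harm the furan or its acetal.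

**Carbinol.** Alcohol 10 is traced to the propargylic alcohol 9 and this to ynone 8. Reduction of an alkyne guarantees the (E)-geometry. This matters because a (Z)-alkene with the same carbinol would give the opposite centre. The configuration is set by asymmetric transfer hydrogenation of the alkynyl ketone, a reduction that distinguishes well between an alkynyl and an alkyl residue. Resolution of the racemic alcohol by enzymatic acylation was considered. It was set aside because the propenyl and furylmethyl groups are of similar size, so the enantiomer preference cannot be predicted. Addition of a furylmethyl metal to an enal was also avoided, since such metals can react through the ring carbon next to the CH2 group.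

**Ring A building block.** Ynone 8 is cut at the CO–alkyne bond to the morpholine amide 6 and the alkynyl Grignard reagent 7. Amide 6 is cut at the bond between C4 of ring A and its CH2 to bromide 3 and the bromoacetamide 4, which reacts through its zinc enolate 5. Bromide 3 is the acetal of the commercial aldehyde 1 with diol 2. The 2,4-pattern of ring A is therefore bought, not made.

**Ring C fragment.** Ketone 23 comes from alcohol 22 by oxidation. Alcohol 22 is cut at the bond between C3 of ring C and the tether to 3-bromofuran 20 and the terminal alkene 19, joined through borane 21. Alkene 19 is the adduct of aldehyde 17 and the allyl Grignard reagent 18.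

## Alternatives that were turned down

**Alternative 1: ring A built last from a butenolide.**
- Disconnection: the bond between C2 of ring A and the alkene carbon is cut, and ring A is traced to the lactone A2.
- Forward key step: an organocerium reagent made from the (E)-alkenyl iodide A3 adds to the lactone carbonyl of A2, and acidic work-up dehydrates the lactol to the furan A1.
- For it: ring A is formed late and convergently, and the alkene geometry comes from a defined alkenyl iodide. On these two points it is stronger than the chosen route.
- Against it: it does not address the stereocentre, since A2 must already carry the (S)-methyl centre and rings B and C. The γ-protons of a butenolide are acidic, so enolisation to a 2-oxidofuran competes with 1,2-addition. After A1, desilylation and two oxidations are needed, and the chlorite oxidation would expose three electron-rich furans to hypochlorite.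
- Comparison: the chosen route solves the stereochemical problem directly and ends with an olefination and a saponification, with no oxidant near the furans.

**Alternative 2: asymmetric methylalumination.**
- Disconnection: the C–CH3 bond at the stereocentre.
- Forward key step: the terminal alkene of the allylfuran A5 undergoes methyl–aluminium addition under a chiral zirconocene catalyst to give the alane A4.
- For it: the centre is created catalytically from an achiral alkene in one step, with rings B and C in place. In step count to the stereocentre it is stronger than the chosen route.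
- Against it: methylalumination of simple monosubstituted alkenes is known to be only moderately enantioselective, and neither A4 nor its derivatives offer a handle for enrichment. Strongly Lewis acidic aluminium species meet two furans. The primary C–Al bond must still be joined to a two-carbon unit bearing ring A by an sp3–sp3 coupling, which adds steps and homocoupling risk.
- Comparison: the chosen route accepts more steps for a centre whose configuration comes from a highly selective ketone reduction and a stereospecific rearrangement.

**Alternative 3: asymmetric hydrogenation of a furyl alkene.**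
- Disconnection: no skeletal bond; the two hydrogens at the methyl-bearing carbon and its neighbour are removed to give the (E)-trisubstituted alkene A7 conjugated to ring B.
- Forward key step: hydrogenation of A7 with a cationic iridium phosphinooxazoline catalyst gives A6.
- For it: the alkene can be assembled from two achiral halves, and the stereocentre is set late and catalytically. In convergence and modularity it equals or beats the chosen route.
- Against it: the prochiral carbon carries a methyl group and a primary alkyl chain, so face selection depends entirely on the ligand. The 2-furyl oxygen can coordinate to the metal. (E)- and (Z)-A7 give opposite enantiomers, so the alkene must be geometrically pure. Iridium hydrides are acidic, related catalysts reduce furans, and three furans are present.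
- Comparison: the chosen route offers stereocontrol dictated by a pericyclic mechanism and independent of ligand screening, exercised while only one furan is in the molecule.

Key step: step 6

Remarks on the chemistry:
- Compounds 4, 7, 11, 15, 17, 18 and 28 are taken as commercial reagents.
- The descriptor of the methyl-bearing centre changes from (R) in 13 to (S) from 14 onwards. This is only a change of substituent priorities; the spatial arrangement stays the same.

## Route

Step 1
Reactants: 1 4-bromofuran-2-carbaldehyde; 2 ethane-1,2-diol
Product: 3 2-(4-bromofuran-2-yl)-1,3-dioxolane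
Conditions: p-TsOH·H2O (cat.), toluene, reflux, Dean–Stark
Reagents that add atoms: none
Why: Acid-catalysed acetalisation driven by azeotropic removal of water; the electron-poor bromofuran tolerates catalytic sulfonic acid, and the dioxolane masks the aldehyde through the organometallic steps that follow.

Step 2
Reactants: 3 2-(4-bromofuran-2-yl)-1,3-dioxolane; 4 2-bromo-1-(morpholin-4-yl)ethan-1-one
Product: 6 2-[5-(1,3-dioxolan-2-yl)furan-3-yl]-1-(morpholin-4-yl)ethan-1-one, via Reformatsky reagent 5 (not isolated)
Conditions: 4, Zn dust (Me3SiCl-activated), THF, 25 °C; then 3, Pd(dba)2 (2 mol %), P(t-Bu)3 (2 mol %), THF, 25–50 °C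
Reagents that add atoms: none
Why: Palladium-catalysed α-arylation of an amide zinc enolate (Negishi-type coupling of a Reformatsky reagent); the neutral zinc enolate spares the acetal and the acidic C5–H of the furan and installs the ring A CH2 together with an acylating group in one operation.

Step 3
Reactants: 6 2-[5-(1,3-dioxolan-2-yl)furan-3-yl]-1-(morpholin-4-yl)ethan-1-one; 7 prop-1-yn-1-ylmagnesium bromide
Product: 8 1-[5-(1,3-dioxolan-2-yl)furan-3-yl]pent-3-yn-2-one
Conditions: 7 (0.5 M in THF, 2.5 equiv), THF, 0 → 25 °C; then H2O
Reagents that add atoms: none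
Why: Acyl substitution on a morpholine amide, which behaves like an N-methoxy-N-methylamide: the carbonyl is released only on work-up, so the weakly basic alkynyl Grignard reagent adds once and the ynone is not attacked further.

Step 4
Reactants: 8 1-[5-(1,3-dioxolan-2-yl)furan-3-yl]pent-3-yn-2-one
Product: 9 (2R)-1-[5-(1,3-dioxolan-2-yl)furan-3-yl]pent-3-yn-2-ol
Conditions: Ru[(R,R)-TsNCH(Ph)CH(Ph)NH](η6-p-cymene) (1 mol %), i-PrOH, 25 °C
Reagents that add atoms: none
Why: Noyori asymmetric transfer hydrogenation of an alkynyl ketone; hydride and proton are delivered through the six-membered outer-sphere transition state with the alkyne in the place usually taken by an aryl group, so the (R,R)-diamine should give the (R)-carbinol, and the base-free amido complex avoids isomerisation of the acidic furylmethyl ynone.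

Step 5
Reactants: 9 (2R)-1-[5-(1,3-dioxolan-2-yl)furan-3-yl]pent-3-yn-2-ol
Product: 10 (2R,3E)-1-[5-(1,3-dioxolan-2-yl)furan-3-yl]pent-3-en-2-ol
Conditions: NaAlH2(OCH2CH2OMe)2 (2 equiv), THF, 0 → 25 °C; then aq. potassium sodium tartrate
Reagents that add atoms: none
Why: Hydroxyl-directed trans-hydroalumination of a propargylic alcohol; intramolecular hydride delivery from the alkoxyaluminate and protonolysis of the alkenyl–aluminium bond give only the (E)-alkene and do not touch the carbinol centre.

Step 6
Reactants: 10 (2R,3E)-1-[5-(1,3-dioxolan-2-yl)furan-3-yl]pent-3-en-2-ol; 11 1,1-dimethoxy-N,N-dimethylethan-1-amine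
Product: 13 (3R,4E)-6-[5-(1,3-dioxolan-2-yl)furan-3-yl]-N,N,3-trimethylhex-4-enamide, via ketene N,O-acetal 12 (not isolated)
Conditions: 11 (5 equiv), toluene, 110 °C, MeOH distilled off (xylene, 140 °C if slow)
Reagents that add atoms: none
Why: The secondary alcohol exchanges one methoxy group of 11, and loss of a second methanol gives ketene N,O-acetal 12, which undergoes a concerted suprafacial [3,3]-sigmatropic shift (Eschenmoser–Claisen rearrangement of an enantioenriched secondary (E)-allylic alcohol, the classical case of 1,3-chirality transfer). The C2–O bond of the pentenyl unit breaks and the bond between C4 and the ketene CH2 forms on the same face of the allyl system; no ring is closed. The new methyl-bearing centre is controlled by the (R)-carbinol and the (E)-propenyl geometry: in the chair the furylmethyl group lies pseudo-equatorial, so the CH2 reaches the face of C4 that gives the (3R)-amide with a new (E)-alkene. Because the migrating terminus is an unsubstituted CH2, chair and boat arrangements lead to the same centre; the only leak is the conformer with the furylmethyl group pseudo-axial, which would give the (Z)-alkene and the opposite configuration. That conformer suffers a 1,3-diaxial clash with the dimethylamino group on the ketene carbon, and this secures the selectivity the step needs. The medium is neutral, so the furan and its dioxolane should survive, and the amide carbon ends up two bonds from the stereocentre, where C2 of ring B is required.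

Step 7
Reactants: 13 (3R,4E)-6-[5-(1,3-dioxolan-2-yl)furan-3-yl]-N,N,3-trimethylhex-4-enamide
Product: 14 (3S)-6-[5-(1,3-dioxolan-2-yl)furan-3-yl]-N,N,3-trimethylhexanamide
Conditions: 2-O2NC6H4SO2NHNH2 (excess, in portions), Et3N, CH2Cl2, 25 °C
Reagents that add atoms: none
Why: Diimide reduction: the diazene formed in the flask transfers two hydrogens to the unpolarised 1,2-disubstituted alkene through a concerted six-centre transition state, while the aromatic furan, the amide and the acetal are not reduced; the basic anhydrous medium keeps the dioxolane intact and the stereocentre is not involved.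

Step 8
Reactants: 14 (3S)-6-[5-(1,3-dioxolan-2-yl)furan-3-yl]-N,N,3-trimethylhexanamide; 15 methyllithium
Product: 16 (4S)-7-[5-(1,3-dioxolan-2-yl)furan-3-yl]-4-methylheptan-2-one
Conditions: 15 (1.6 M in Et2O, 2 equiv), THF, −78 → 0 °C; then H2O
Reagents that add atoms: none
Why: Addition of an organolithium to a tertiary amide stops at the ketone oxidation level because the carbonyl is set free only on hydrolysis; the new carbonyl carbon is the future C2 of ring B and the methyl group its C3.

Step 9
Reactants: 17 2-{[tert-butyl(dimethyl)silyl]oxy}acetaldehyde; 18 prop-2-en-1-ylmagnesium bromide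
Product: 19 1-{[tert-butyl(dimethyl)silyl]oxy}pent-4-en-2-ol (racemic)
Conditions: 18 (1.0 M in Et2O), Et2O, −78 °C; then H2O
Reagents that add atoms: none
Why: Grignard addition to an aldehyde; the carbinol is racemic, which is of no consequence because it is oxidised in step 11.

Step 10
Reactants: 19 1-{[tert-butyl(dimethyl)silyl]oxy}pent-4-en-2-ol; 20 3-bromofuran
Product: 22 1-{[tert-butyl(dimethyl)silyl]oxy}-5-(furan-3-yl)pentan-2-ol (racemic), via B-alkyl-9-BBN borane 21 (not isolated)
Conditions: 9-BBN (2.2 equiv), THF, 0 → 25 °C; then 20, PdCl2(dppf) (5 mol %), aq. K3PO4, DMF, 50 °C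
Reagents that add atoms: none
Why: Anti-Markovnikov hydroboration of the terminal alkene followed by B-alkyl Suzuki–Miyaura coupling with the heteroaryl bromide; the second equivalent of borane is taken up by the free hydroxyl as a borinate, which the aqueous base cleaves again.

Step 11
Reactants: 22 1-{[tert-butyl(dimethyl)silyl]oxy}-5-(furan-3-yl)pentan-2-ol
Product: 23 1-{[tert-butyl(dimethyl)silyl]oxy}-5-(furan-3-yl)pentan-2-one
Conditions: Dess–Martin periodinane, NaHCO3, CH2Cl2, 0 → 25 °C
Reagents that add atoms: none
Why: Buffered hypervalent-iodine oxidation of a secondary alcohol under neutral conditions that leave the furan and the silyl ether untouched.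

Step 12
Reactants: 16 (4S)-7-[5-(1,3-dioxolan-2-yl)furan-3-yl]-4-methylheptan-2-one; 23 1-{[tert-butyl(dimethyl)silyl]oxy}-5-(furan-3-yl)pentan-2-one
Product: 25 (8S)-4-({[tert-butyl(dimethyl)silyl]oxy}methyl)-11-[5-(1,3-dioxolan-2-yl)furan-3-yl]-1-(furan-3-yl)-4-hydroxy-8-methylundecan-6-one (both C4 epimers), via lithium enolate 24 (not isolated)
Conditions: LiN(i-Pr)2 (1.05 equiv), THF, −78 °C; then 23, −78 °C; AcOH (1.1 equiv) in THF, −78 °C
Reagents that add atoms: none
Why: Directed aldol addition: kinetic deprotonation occurs at the methyl group, the less hindered α-position, and the lithium enolate adds to the α-silyloxy ketone, whose carbonyl is activated by the neighbouring oxygen; the new carbinol centre is uncontrolled but is lost on aromatisation.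

Step 13
Reactants: 25 (8S)-4-({[tert-butyl(dimethyl)silyl]oxy}methyl)-11-[5-(1,3-dioxolan-2-yl)furan-3-yl]-1-(furan-3-yl)-4-hydroxy-8-methylundecan-6-one
Product: 27 4-[(4S)-5-{4-[3-(furan-3-yl)propyl]furan-2-yl}-4-methylpentyl]furan-2-carbaldehyde, via keto diol aldehyde 26 (not isolated)
Conditions: 1 M aq. HCl/THF (1:3), 25 °C
Reagents that add atoms: water O
Why: Aqueous acid hydrolyses the dioxolane and the silyl ether; the freed primary hydroxyl closes onto the ketone (5-exo-trig hemiketal) and two dehydrations driven by aromatisation give ring B as a 2,4-disubstituted furan (furan annulation of an aldol from an α-oxygenated ketone). The stereocentre is β to the carbonyl and cannot epimerise.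

Step 14
Reactants: 27 4-[(4S)-5-{4-[3-(furan-3-yl)propyl]furan-2-yl}-4-methylpentyl]furan-2-carbaldehyde; 28 ethyl 2-(triphenyl-λ5-phosphanylidene)propanoate
Product: 29 ethyl (2E)-3-{4-[(4S)-5-{4-[3-(furan-3-yl)propyl]furan-2-yl}-4-methylpentyl]furan-2-yl}-2-methylprop-2-enoate
Conditions: 28 (1.5 equiv), toluene, 80 °C
Reagents that add atoms: none
Why: Wittig olefination with a stabilised α-methyl ylide; reversible addition leads to the thermodynamically preferred (E)-trisubstituted enoate with the ester trans to the furan.

Step 15
Reactants: 29 ethyl (2E)-3-{4-[(4S)-5-{4-[3-(furan-3-yl)propyl]furan-2-yl}-4-methylpentyl]furan-2-yl}-2-methylprop-2-enoate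
Product: 30 (2E)-3-{4-[(4S)-5-{4-[3-(furan-3-yl)propyl]furan-2-yl}-4-methylpentyl]furan-2-yl}-2-methylprop-2-enoic acid
Conditions: LiOH·H2O, THF/MeOH/H2O, 25–40 °C; then 0.5 M HCl to pH 4, 0 °C
Reagents that add atoms: lithium hydroxide [Li+].[OH-]
Why: Saponification by acyl–oxygen cleavage; base affects neither the furans, the alkene geometry nor the remote stereocentre, and the acid is liberated at a pH the furans tolerate.

## Compound list

1 | 4-bromofuran-2-carbaldehyde | O=Cc1cc(Br)co1 | starting material
2 | ethane-1,2-diol | OCCO | starting material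
3 | 2-(4-bromofuran-2-yl)-1,3-dioxolane | Brc1coc(C2OCCO2)c1 | intermediate
4 | 2-bromo-1-(morpholin-4-yl)ethan-1-one | O=C(CBr)N1CCOCC1 | starting material
5 | bromo[2-(morpholin-4-yl)-2-oxoethyl]zinc (Reformatsky reagent) | Br[Zn]CC(=O)N1CCOCC1 | intermediate (not isolated)
6 | 2-[5-(1,3-dioxolan-2-yl)furan-3-yl]-1-(morpholin-4-yl)ethan-1-one | O=C(Cc1coc(C2OCCO2)c1)N1CCOCC1 | intermediate
7 | prop-1-yn-1-ylmagnesium bromide | CC#C[Mg]Br | starting material
8 | 1-[5-(1,3-dioxolan-2-yl)furan-3-yl]pent-3-yn-2-one | CC#CC(=O)Cc1coc(C2OCCO2)c1 | intermediate
9 | (2R)-1-[5-(1,3-dioxolan-2-yl)furan-3-yl]pent-3-yn-2-ol | CC#C[C@H](O)Cc1coc(C2OCCO2)c1 | intermediate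
10 | (2R,3E)-1-[5-(1,3-dioxolan-2-yl)furan-3-yl]pent-3-en-2-ol | C/C=C/[C@H](O)Cc1coc(C2OCCO2)c1 | intermediate
11 | 1,1-dimethoxy-N,N-dimethylethan-1-amine | CC(OC)(OC)N(C)C | starting material
12 | 1-{[(2R,3E)-1-[5-(1,3-dioxolan-2-yl)furan-3-yl]pent-3-en-2-yl]oxy}-N,N-dimethylethen-1-amine | C/C=C/[C@H](OC(=C)N(C)C)Cc1coc(C2OCCO2)c1 | intermediate (not isolated)
13 | (3R,4E)-6-[5-(1,3-dioxolan-2-yl)furan-3-yl]-N,N,3-trimethylhex-4-enamide | CN(C)C(=O)C[C@@H](C)/C=C/Cc1coc(C2OCCO2)c1 | intermediate
14 | (3S)-6-[5-(1,3-dioxolan-2-yl)furan-3-yl]-N,N,3-trimethylhexanamide | CN(C)C(=O)C[C@@H](C)CCCc1coc(C2OCCO2)c1 | intermediate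
15 | methyllithium | [Li]C | starting material
16 | (4S)-7-[5-(1,3-dioxolan-2-yl)furan-3-yl]-4-methylheptan-2-one | CC(=O)C[C@@H](C)CCCc1coc(C2OCCO2)c1 | intermediate
17 | 2-{[tert-butyl(dimethyl)silyl]oxy}acetaldehyde | CC(C)(C)[Si](C)(C)OCC=O | starting material
18 | prop-2-en-1-ylmagnesium bromide | C=CC[Mg]Br | starting material
19 | 1-{[tert-butyl(dimethyl)silyl]oxy}pent-4-en-2-ol (racemic) | CC(C)(C)[Si](C)(C)OCC(O)CC=C | intermediate
20 | 3-bromofuran | Brc1ccoc1 | starting material
21 | 9-(4-{[9-borabicyclo[3.3.1]nonan-9-yl]oxy}-5-{[tert-butyl(dimethyl)silyl]oxy}pentyl)-9-borabicyclo[3.3.1]nonane | CC(C)(C)[Si](C)(C)OCC(OB1C2CCCC1CCC2)CCCB1C2CCCC1CCC2 | intermediate (not isolated)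
22 | 1-{[tert-butyl(dimethyl)silyl]oxy}-5-(furan-3-yl)pentan-2-ol (racemic) | CC(C)(C)[Si](C)(C)OCC(O)CCCc1ccoc1 | intermediate
23 | 1-{[tert-butyl(dimethyl)silyl]oxy}-5-(furan-3-yl)pentan-2-one | CC(C)(C)[Si](C)(C)OCC(=O)CCCc1ccoc1 | intermediate
24 | lithium (4S)-7-[5-(1,3-dioxolan-2-yl)furan-3-yl]-4-methylhept-1-en-2-olate | [Li]OC(=C)C[C@@H](C)CCCc1coc(C2OCCO2)c1 | intermediate (not isolated)
25 | (8S)-4-({[tert-butyl(dimethyl)silyl]oxy}methyl)-11-[5-(1,3-dioxolan-2-yl)furan-3-yl]-1-(furan-3-yl)-4-hydroxy-8-methylundecan-6-one (both C4 epimers) | CC(C)(C)[Si](C)(C)OCC(O)(CCCc1ccoc1)CC(=O)C[C@@H](C)CCCc1coc(C2OCCO2)c1 | intermediate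
26 | 4-[(4S)-11-(furan-3-yl)-8-hydroxy-8-(hydroxymethyl)-4-methyl-6-oxoundecyl]furan-2-carbaldehyde (both C8 epimers) | O=Cc1cc(CCC[C@H](C)CC(=O)CC(O)(CO)CCCc2ccoc2)co1 | intermediate (not isolated)
27 | 4-[(4S)-5-{4-[3-(furan-3-yl)propyl]furan-2-yl}-4-methylpentyl]furan-2-carbaldehyde | O=Cc1cc(CCC[C@H](C)Cc2cc(CCCc3ccoc3)co2)co1 | intermediate
28 | ethyl 2-(triphenyl-λ5-phosphanylidene)propanoate | CCOC(=O)C(C)=P(c1ccccc1)(c1ccccc1)c1ccccc1 | starting material
29 | ethyl (2E)-3-{4-[(4S)-5-{4-[3-(furan-3-yl)propyl]furan-2-yl}-4-methylpentyl]furan-2-yl}-2-methylprop-2-enoate | C/C(=C\c1cc(CCC[C@H](C)Cc2cc(CCCc3ccoc3)co2)co1)C(=O)OCC | intermediate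
30 | (2E)-3-{4-[(4S)-5-{4-[3-(furan-3-yl)propyl]furan-2-yl}-4-methylpentyl]furan-2-yl}-2-methylprop-2-enoic acid | C/C(=C\c1cc(CCC[C@H](C)Cc2cc(CCCc3ccoc3)co2)co1)C(=O)O | target

## Step count and least certain steps

Total: 15 steps. Longest linear sequence: 12 steps (steps 1–8 and 12–15). The ring C fragment takes 3 steps (9–11) and joins in step 12.

**Step 6 (key step).**
- What may go wrong: part of the material could rearrange through the conformer with the furylmethyl group pseudo-axial. That gives the (Z)-amide with the opposite centre, and after saturation it lowers the optical purity. At 110–140 °C the activated alcohol could also eliminate towards a diene conjugated with the furan, because the furylmethyl protons are acidified.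
- Fallback (Ireland–Claisen at low temperature, same disconnection): it sets out from 10. Acetylation (Ac2O, pyridine) gives (2R,3E)-1-[5-(1,3-dioxolan-2-yl)furan-3-yl]pent-3-en-2-yl acetate F1. Enolisation and O-silylation (LiN(i-Pr)2, Me3SiCl, THF, −78 °C) and warming to 25 °C bring about the rearrangement of the silyl ketene acetal. Mild aqueous work-up gives (3R,4E)-6-[5-(1,3-dioxolan-2-yl)furan-3-yl]-3-methylhex-4-enoic acid F2. Coupling of F2 with dimethylamine (carbodiimide, 1-hydroxybenzotriazole) comes back to the route at 13.

**Step 12.**
- What may go wrong: the aldol addition to a ketone is reversible, and proton transfer from the enolisable ketone 23 to enolate 24 competes. Both would return the two ketones or scramble the enolate position.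
- Fallback (irreversible acetylide addition in place of the enolate): it sets out from 16. Trapping the kinetic enolate with ClP(O)(OEt)2 gives diethyl (4S)-7-[5-(1,3-dioxolan-2-yl)furan-3-yl]-4-methylhept-1-en-2-yl phosphate F3. Elimination with LiN(i-Pr)2 (2.2 equiv) gives the terminal alkyne 2-{4-[(4S)-4-methylhept-6-yn-1-yl]furan-2-yl}-1,3-dioxolane F4. Its lithium acetylide (n-BuLi, THF, −78 °C) adds to 23 to give (8S)-4-({[tert-butyl(dimethyl)silyl]oxy}methyl)-11-[5-(1,3-dioxolan-2-yl)furan-3-yl]-1-(furan-3-yl)-8-methylundec-5-yn-4-ol F5. Bu4NF gives (6S)-9-[5-(1,3-dioxolan-2-yl)furan-3-yl]-2-[3-(furan-3-yl)propyl]-6-methylnon-3-yne-1,2-diol F6. AgNO3 on silica gel effects 5-endo-dig hydroalkoxylation and loss of water to 2-{4-[(4S)-5-{4-[3-(furan-3-yl)propyl]furan-2-yl}-4-methylpentyl]furan-2-yl}-1,3-dioxolane F7. Pyridinium p-toluenesulfonate in wet acetone hydrolyses the acetal, and the sequence comes back at 27.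

**Step 13.**
- What may go wrong: the dioxolane is hydrolysed quickly, while desilylation and cyclodehydration are slower. A free furfural-type aldehyde therefore stands in aqueous acid beside electron-rich furans, which invites acid-catalysed hydroxyalkylation and oligomerisation, or hydrolytic opening of a furan.
- Fallback (staged, with the acetal removed last and alone): it sets out from 25. HF·pyridine in THF/pyridine at 0 °C removes the silyl group without base, so no retro-aldol is expected, and gives (8S)-11-[5-(1,3-dioxolan-2-yl)furan-3-yl]-1-(furan-3-yl)-4-hydroxy-4-(hydroxymethyl)-8-methylundecan-6-one F8. Pyridinium p-toluenesulfonate with 4 Å molecular sieves in CH2Cl2 effects the cyclodehydration under anhydrous conditions and leads to the dioxolane-protected trifuran F7 already described. Hydrolysis of the acetal in wet acetone comes back at 27.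

**Step 2.**
- What may go wrong: oxidative addition to the electron-rich 3-bromofuran may be slow, so that protonation or homocoupling of the zinc enolate 5 takes over.
- Fallback (classical C1 homologation, then acylation of a furylmethylzinc): it sets out from 3. Bromine–lithium exchange (n-BuLi, THF, −78 °C) and formylation with DMF give 5-(1,3-dioxolan-2-yl)furan-3-carbaldehyde F9. NaBH4 gives [5-(1,3-dioxolan-2-yl)furan-3-yl]methanol F10. MeSO2Cl, LiCl and 2,4,6-collidine in DMF give 2-[4-(chloromethyl)furan-2-yl]-1,3-dioxolane F11. Zinc insertion (Zn, LiCl, THF) gives chloro{[5-(1,3-dioxolan-2-yl)furan-3-yl]methyl}zinc F12. Acylation under Pd(PPh3)4 catalysis with but-2-ynoyl chloride F13, made from but-2-ynoic acid and oxalyl chloride, comes back at ynone 8. The palladium-mediated acylation is preferred to a direct carbonyl addition of F12 because it fixes the new bond at the CH2 carbon and not at the neighbouring ring carbon.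

## Further compounds

F1 | step 6 | (2R,3E)-1-[5-(1,3-dioxolan-2-yl)furan-3-yl]pent-3-en-2-yl acetate | C/C=C/[C@H](OC(C)=O)Cc1coc(C2OCCO2)c1
F2 | step 6 | (3R,4E)-6-[5-(1,3-dioxolan-2-yl)furan-3-yl]-3-methylhex-4-enoic acid | OC(=O)C[C@@H](C)/C=C/Cc1coc(C2OCCO2)c1
F3 | step 12 | diethyl (4S)-7-[5-(1,3-dioxolan-2-yl)furan-3-yl]-4-methylhept-1-en-2-yl phosphate | CCOP(=O)(OCC)OC(=C)C[C@@H](C)CCCc1coc(C2OCCO2)c1
F4 | step 12 | 2-{4-[(4S)-4-methylhept-6-yn-1-yl]furan-2-yl}-1,3-dioxolane | C#CC[C@@H](C)CCCc1coc(C2OCCO2)c1
F5 | step 12 | (8S)-4-({[tert-butyl(dimethyl)silyl]oxy}methyl)-11-[5-(1,3-dioxolan-2-yl)furan-3-yl]-1-(furan-3-yl)-8-methylundec-5-yn-4-ol | CC(C)(C)[Si](C)(C)OCC(O)(CCCc1ccoc1)C#CC[C@@H](C)CCCc1coc(C2OCCO2)c1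
F6 | step 12 | (6S)-9-[5-(1,3-dioxolan-2-yl)furan-3-yl]-2-[3-(furan-3-yl)propyl]-6-methylnon-3-yne-1,2-diol | OCC(O)(CCCc1ccoc1)C#CC[C@@H](C)CCCc1coc(C2OCCO2)c1
F7 | step 12 | 2-{4-[(4S)-5-{4-[3-(furan-3-yl)propyl]furan-2-yl}-4-methylpentyl]furan-2-yl}-1,3-dioxolane | C1COC(O1)c1cc(CCC[C@H](C)Cc2cc(CCCc3ccoc3)co2)co1
F8 | step 13 | (8S)-11-[5-(1,3-dioxolan-2-yl)furan-3-yl]-1-(furan-3-yl)-4-hydroxy-4-(hydroxymethyl)-8-methylundecan-6-one | OCC(O)(CCCc1ccoc1)CC(=O)C[C@@H](C)CCCc1coc(C2OCCO2)c1
F9 | step 2 | 5-(1,3-dioxolan-2-yl)furan-3-carbaldehyde | O=Cc1coc(C2OCCO2)c1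
F10 | step 2 | [5-(1,3-dioxolan-2-yl)furan-3-yl]methanol | OCc1coc(C2OCCO2)c1
F11 | step 2 | 2-[4-(chloromethyl)furan-2-yl]-1,3-dioxolane | ClCc1coc(C2OCCO2)c1
F12 | step 2 | chloro{[5-(1,3-dioxolan-2-yl)furan-3-yl]methyl}zinc | Cl[Zn]Cc1coc(C2OCCO2)c1
F13 | step 2 | but-2-ynoyl chloride | CC#CC(=O)Cl
A1 | alternative 1 | tert-butyl(dimethyl){[(2E)-2-methyl-3-{4-[(4S)-4-methyl-5-{4-[3-(furan-3-yl)propyl]furan-2-yl}pentyl]furan-2-yl}prop-2-en-1-yl]oxy}silane | C/C(=C\c1cc(CCC[C@H](C)Cc2cc(CCCc3ccoc3)co2)co1)CO[Si](C)(C)C(C)(C)C
A2 | alternative 1 | 4-[(4S)-5-{4-[3-(furan-3-yl)propyl]furan-2-yl}-4-methylpentyl]furan-2(5H)-one | O=C1C=C(CCC[C@H](C)Cc2cc(CCCc3ccoc3)co2)CO1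
A3 | alternative 1 | tert-butyl{[(2E)-3-iodo-2-methylprop-2-en-1-yl]oxy}dimethylsilane | C/C(=C\I)CO[Si](C)(C)C(C)(C)C
A4 | alternative 2 | dimethyl[(2R)-2-methyl-3-{4-[3-(furan-3-yl)propyl]furan-2-yl}propyl]alane | C[Al](C)C[C@H](C)Cc1cc(CCCc2ccoc2)co1
A5 | alternative 2 | 2-(prop-2-en-1-yl)-4-[3-(furan-3-yl)propyl]furan | C=CCc1cc(CCCc2ccoc2)co1
A6 | alternative 3 | triisopropyl({4-[(4S)-4-methyl-5-{4-[3-(furan-3-yl)propyl]furan-2-yl}pentyl]furan-2-yl}methoxy)silane | CC(C)[Si](OCc1cc(CCC[C@H](C)Cc2cc(CCCc3ccoc3)co2)co1)(C(C)C)C(C)C
A7 | alternative 3 | triisopropyl({4-[(4E)-4-methyl-5-{4-[3-(furan-3-yl)propyl]furan-2-yl}pent-4-en-1-yl]furan-2-yl}methoxy)silane | CC(C)[Si](OCc1cc(CCC/C(C)=C/c2cc(CCCc3ccoc3)co2)co1)(C(C)C)C(C)C
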